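A small charge of reagent, 0.800 equiv on the substrate in south-east, which is smaller than the 1.60 equiv of east, looks like a cap on the target. We write its balance to see whether it is one.

| setting | midnight | dusk | autumn | east | south-east |
|---|---|---|---|---|---|
| substrate | 0.070 M (fed, over 2.0 min) | 0.29 M (fed, over 2.0 min) | 0.10 M (fed, over 2.0 min) | 0.40 M | 0.10 M (fed, over 2.0 min) |
| reagent | 0.80 equiv | 0.80 equiv | 1.1 equiv | 1.60 equiv | 0.800 equiv |
| remark | run made earlier; the fed solution adds 0.25 times the starting volume | run made earlier; the fed solution adds 0.25 times the starting volume | run made earlier; the fed solution adds 0.25 times the starting volume | everything together at the start, the whole solution of substrate included, so that from the start the volume is larger by 0.25 times the starting volume | the fed solution adds 0.25 times the starting volume |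
| time |  |  |  | 25 min | 25 min |

| run | time / min | target / % | substrate / % |
|---|---|---|---|
| midnight | 0.667 | 0.2 | 31.4 |
| midnight | 2.00 | 0.4 | 85.1 |
| midnight | 4.00 | 3.6 | 61.1 |
| midnight | 5.00 | 4.6 | 51.6 |
| midnight | 8.00 | 8.4 | 31.7 |
| midnight | 10.0 | 11.2 | 22.7 |
| midnight | 12.0 | 13.1 | 15.8 |
| dusk | 1.00 | 0.5 | 45.2 |
| dusk | 1.50 | 0.7 | 65.5 |
| dusk | 2.50 | 2.9 | 77.8 |
| dusk | 4.00 | 5.5 | 61.0 |
| dusk | 5.00 | 8.6 | 51.9 |
| dusk | 8.00 | 12.4 | 31.6 |
| dusk | 12.0 | 15.0 | 16.7 |
| autumn | 2.50 | 2.0 | 77.4 |
| autumn | 5.00 | 6.0 | 51.7 |
| autumn | 8.00 | 11.4 | 31.3 |
| autumn | 10.0 | 12.5 | 22.6 |
| autumn | 12.0 | 15.7 | 16.5 |

(readings scatter by 0.5 percentage points)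

- amounts are per litre of the starting volume; all of the dose is in the solution fed
- what was read earlier has a scatter of 0.5 percentage points, one standard deviation
- steps under discussion: target <-> isomer of the product; reagent + intermediate -> target; substrate -> intermediate; substrate -> side product B; substrate -> side product A
- where the amount of substrate changes, what is given in equivalents or mol% on it follows
- percentages count the whole charge, also what has not yet gone in

* the flask that ends with the higher amount of target, in percent of the substrate charged, or "neither" when 2 percentage points or less lies between them (east / south-east / neither)
* final target, as a percentage of the substrate charged, in east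
* final target, as a percentage of the substrate charged, in south-east

Reagent spent leaves as target or its isomer, and substrate reaches reagent through intermediate, one of its three exits. So we want f, the fraction of spent substrate that takes this exit. Two separate stretches of dusk give it: up to 5.00 min, target over substrate lost is 0.179, and from there to 12.0 min, target gained over substrate lost is 0.182. They agree. In autumn the same stretches part, at 0.124 and 0.276. Dusk holds twice the reagent per litre, so we read autumn as intermediate queuing early and draining late. Each autumn stretch then cheats, in opposite directions, and autumn's whole span returns 0.188. We carry dusk's whole span, f = 0.180, a reading that counts target and leaves out what stands as isomer or intermediate.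

Dusk's substrate, read between those two times, has a half-life of 4.28 min. At 5.00 min the substrate reads 51.6% in midnight, 51.9% in dusk and 51.7% in autumn, so we carry that half-life over and expect nearly all of the substrate spent by 25 min in east and south-east. Now the balance. The reagent call is f divided by the equivalents charged, the fraction of its own charge that the reagent must give up once the substrate is spent: 22.5% in south-east and 11.3% in east. Both lie below the whole charge, so we take substrate as the limiting reagent in both flasks. Target, isomer and leftover intermediate should then sum to about f of the charge in each, so we expect target near f in both flasks and name neither flask as ahead.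

The forecast, from the same runs, says neither too, but puts target at 14% in east and 15% in south-east, each below our f, and argues that “East makes target earlier, so it isomerises longer”.

The simulation gives neither, with 17.4% in east and 17.4% in south-east.

    target ⇌ isomer of the product (K = 19.0, k = 0.00459 min⁻¹)
    reagent + intermediate → target (k = 7.96 M⁻¹ min⁻¹)
    substrate → intermediate (k = 0.0321 min⁻¹)
    substrate → side product B (k = 0.0675 min⁻¹)
    substrate → side product A (k = 0.0664 min⁻¹)

South-east has spent 23.4% of its reagent against a call of 22.5%, and east 11.9% against 11.3%. Neither flask is at rest at 25 min: substrate stands at 1.9% in south-east and 1.6% in east, and the relaxation half-life of target and isomer in east, 143 min, is longer than that time. By 250 min, south-east's reagent goes from 76.6% to 75.8%, while its isomer climbs from 1.35% to 12.6%. Target by then has fallen to 6.71% in south-east and 6.63% in east.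

The earlier runs and the new flask were generated by integration for an exercise, and the scatter is random.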